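Laying two runs over each other on enzyme times time can hide an enzyme that wears out with use, so I compared them at equal conversion instead.

the same everywhere: substrate 0.10 M
- autumn: enzyme 0.025 mol%; run made earlier
- noon: enzyme 0.1 mol%; run made earlier
- flask: enzyme 0.05 mol%

- autumn (time / h: target / %): 2.00: 1.7; 4.00: 5.7; 6.00: 10.8; 8.00: 12.2; 10.0: 13.4; 12.0: 16.9
- noon (time / h: target / %): 0.833: 5.7; 2.50: 15.5; 4.00: 21.1; 6.00: 31.9; 10.0: 47.8; 12.0: 53.9

(standard deviation of a reading: 1 percentage point)

1. apparent order in enzyme when 30% of the substrate are converted (percent change of the rate of making target for one percent more enzyme charged)
2. factor on the rate of making target when 30% of the substrate are converted if enzyme is charged twice over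

- what was read earlier has a scatter of 1 percentage point, one standard deviation

I counted turnovers: the fraction of the charge converted, over the enzyme loading. Noon read 15.5% at 2.50 h, or 155 turnovers; autumn read 16.9% at 12.0 h, or 676. Taken as first order in substrate, noon's constant per unit of enzyme stood at 1.09 times autumn's, though a scatter of 1 percentage point could make that excess by itself. I kept it as a rough reading. Setting each run's mean loss at its middle turnover, it gave 3180 turnovers as the enzyme's working life, the count at which a steady loss per turnover would use it up.

My first answer for the flask was order one, so I put this loss back in. Corrected for noon's loss, the flask's curve starts at a slope of 0.0345 h⁻¹. Reaching 30% costs each enzyme 600 turnovers, which I put at about 11.4 h, with the slope down to 0.0196 h⁻¹. The curve shows no knee, and the whole charge needs 2000 turnovers, fewer than the working life, so it bends on towards the whole charge. A set amount lost from a larger charge matters less, so I took the order as one over the share left, 1.23, and doubling as 2.23.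

The forecast gave 1.03 and 2.04, finding “no sign of catalyst death or product inhibition”. The flask gave 1.2 and 2.25.

    complex → spent catalyst (k = 0.0920 h⁻¹)
    substrate + enzyme ⇌ complex (K = 3.30 M⁻¹, k = 80700 M⁻¹ h⁻¹)
    complex → enzyme + target (k = 279 h⁻¹)

The largest single effect on the order is the passing of complex into spent catalyst: the same flask without that step has an order of 1.0 in place of 1.2. At 15.0 h the flask's 37.3% of target meant 747 turnovers, which against the working life of 3180 makes 23.5% of the enzyme spent, and the flask held 24.6% spent catalyst. With twice the enzyme, each enzyme owes 300 turnovers instead of 600, losing 9.43% instead of 18.9%, and the rate stands at 2.25 times this flask's.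

(The runs were generated by integration for an exercise; noise was put on by code.)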